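**Retrosynthetic overview**
- The plan rests on the oxolane hemiketal ring (bridging O, C10, C1, C2, C3) that spans the ten-membered carbocycle C1–C10. It is a masked γ-hydroxy ketone, and its C10 methyl carbinol with the C1 methylene is a 2,2-disubstituted epoxide opened at CH2.
- C1–C2 is cut first: the lithiated C3 dimethylhydrazone opens the C10 epoxide at C1 and closes the carbocycle, and hydrazone hydrolysis then lets the C10 oxygen close the oxolane onto C3.
- The butenolide (C7, C11, C12, O, C8) with its C8=C9 alkene is carried as a 2,3,4-trisubstituted furan and unveiled last by singlet oxygen and dehydration. Ring order: furan (bought), carbocycle, oxolane, butenolide.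
- The open-chain precursor is cut at C6–C7 into a 3-lithiofuran (3,4-dibromofuran plus C9–C10–C1 from 2-methylglycidol) and a bis-Weinreb amide of (S)-citramalic acid (C3–C6, C4 stereocentre). C6 is set by CBS reduction.

Key step: step 13

Remark: germacrane-type numbering is used: C10 (Me, bridging O), C1, C2, C3 (hemiketal), C4 (Me, OAc), C5, C6 (OH), C7, C8 (lactone O), C9; C11, C12 and C13 are the butenolide α-carbon, carbonyl and acetoxymethyl carbon.
Remark: both enantiomers of 2-methylglycidol are taken as purchasable. The (R)-alcohol is used because the furyl anion is made to open the epoxide ring of its tosylate and the ring is then re-closed on the other CH2, so C10 cannot be scrambled by competing attack at two electrophilic carbons.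

Step 1
Reactants: 1 3,4-dibromofuran
Product: 5 (4-bromofuran-3-yl)methanol, via 3-bromo-4-lithiofuran 2 (not isolated), via lithium hemiaminal alkoxide 3 (not isolated), via 4-bromofuran-3-carbaldehyde 4 (not isolated)
Conditions: n-BuLi (1 equiv), Et2O, −78 °C; DMF, −78 → 0 °C; then MeOH, NaBH4, 0 °C
Reagents that add atoms: N,N-dimethylformamide CN(C)C=O
Why: Bromine–lithium exchange on the symmetric dibromide gives the monolithio species, formylation with DMF and in-flask NaBH4 reduction of the released aldehyde deliver the C13 carbinol, and the second bromine remains as the later handle for C7.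

Step 2
Reactants: 5 (4-bromofuran-3-yl)methanol
Product: 6 [(4-bromofuran-3-yl)methoxy](tert-butyl)dimethylsilane
Conditions: TBSCl, imidazole, DMF, 25 °C
Reagents that add atoms: tert-butyldimethylsilyl chloride CC(C)(C)[Si](C)(C)Cl
Why: Imidazole-mediated silylation masks the C13 alcohol as a TBS ether that tolerates the organolithium steps to come.

Step 3
Reactants: 7 (R)-2-methylglycidol
Product: 8 [(2S)-2-methyloxiran-2-yl]methyl 4-methylbenzenesulfonate
Conditions: TsCl, Et3N, DMAP (cat.), CH2Cl2, 0 °C
Reagents that add atoms: 4-toluenesulfonyl chloride Cc1ccc(cc1)S(=O)(=O)Cl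
Why: Sulfonylation of the primary alcohol touches no bond at the stereocentre (only the CIP descriptor changes) and installs the leaving group used to re-close the epoxide in step 5.

Step 4
Reactants: 6 [(4-bromofuran-3-yl)methoxy](tert-butyl)dimethylsilane and 8 [(2S)-2-methyloxiran-2-yl]methyl 4-methylbenzenesulfonate
Product: 10 (2S)-3-{3-bromo-4-[(tert-butyldimethylsilyloxy)methyl]furan-2-yl}-2-hydroxy-2-methylpropyl 4-methylbenzenesulfonate, via 3-bromo-2-lithiofuran 9 (not isolated)
Conditions: LDA, THF, −78 °C; then 8, BF3·OEt2 (2.5 equiv), −78 °C; aq. NaHCO3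
Reagents that add atoms: none
Why: Bromine-directed deprotonation by LDA occurs at the furan α-carbon next to Br (future C8), and the BF3-promoted organolithium epoxide opening at the ring CH2 (not displacement of the tosylate) forms C8–C9 while the C10–O bond, and so the configuration from 7, is untouched.

Step 5
Reactants: 10 (2S)-3-{3-bromo-4-[(tert-butyldimethylsilyloxy)methyl]furan-2-yl}-2-hydroxy-2-methylpropyl 4-methylbenzenesulfonate
Product: 11 3-bromo-4-[(tert-butyldimethylsilyloxy)methyl]-2-{[(2S)-2-methyloxiran-2-yl]methyl}furan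
Conditions: K2CO3, MeOH, 0 → 25 °C
Reagents that add atoms: none
Why: Intramolecular Williamson closure (3-exo-tet) of the tertiary alkoxide onto the primary tosylate re-forms the epoxide on the other CH2 (future C1) without touching C10.

Step 6
Reactants: 12 (S)-citramalic acid
Product: 13 (2S)-2-hydroxy-N1,N4-dimethoxy-N1,N4,2-trimethylbutanediamide
Conditions: MeNHOMe·HCl (2.6 equiv), EDC·HCl, HOBt, N-methylmorpholine, CH2Cl2, 0 → 25 °C
Reagents that add atoms: N,O-dimethylhydroxylamine hydrochloride CNOC.Cl
Why: Carbodiimide/HOBt amide coupling turns both carboxyl groups into N-methoxy-N-methylamides, the tertiary hydroxyl being too hindered to compete and the C4 stereocentre (no α-hydrogen) unable to epimerise.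

Step 7
Reactants: 13 (2S)-2-hydroxy-N1,N4-dimethoxy-N1,N4,2-trimethylbutanediamide
Product: 14 (2S)-N1,N4-dimethoxy-N1,N4,2-trimethyl-2-(triethylsilyloxy)butanediamide
Conditions: TESOTf, 2,6-lutidine, CH2Cl2, 0 °C
Reagents that add atoms: triethylsilyl trifluoromethanesulfonate CC[Si](CC)(CC)OS(=O)(=O)C(F)(F)F
Why: Silyl triflate silylation removes the acidic tertiary OH and adds to the steric shielding of the neighbouring (C3) amide.

Step 8
Reactants: 11 3-bromo-4-[(tert-butyldimethylsilyloxy)methyl]-2-{[(2S)-2-methyloxiran-2-yl]methyl}furan and 14 (2S)-N1,N4-dimethoxy-N1,N4,2-trimethyl-2-(triethylsilyloxy)butanediamide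
Product: 17 (2S)-4-{4-[(tert-butyldimethylsilyloxy)methyl]-2-{[(2S)-2-methyloxiran-2-yl]methyl}furan-3-yl}-N-methoxy-N,2-dimethyl-4-oxo-2-(triethylsilyloxy)butanamide, via 3-lithiofuran 15 (not isolated), via lithium hemiaminal alkoxide 16 (not isolated)
Conditions: t-BuLi (2 equiv), Et2O, −78 °C; then 14, −78 → −50 °C; aq. NH4Cl
Reagents that add atoms: none
Why: Bromine–lithium exchange followed by Weinreb ketone synthesis forms C6–C7, since the 3-furyllithium adds only to the unhindered CH2-bound amide (the amide on quaternary C4 is shielded), the chelated adduct 16 prevents over-addition, and at −78 °C in ether neither the epoxide nor the neighbouring silyl ether is attacked.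

Step 9
Reactants: 17 furyl ketone (C6 ketone, C3 Weinreb amide)
Product: 18 (2S,4R)-4-hydroxy-4-{4-[(tert-butyldimethylsilyloxy)methyl]-2-{[(2S)-2-methyloxiran-2-yl]methyl}furan-3-yl}-N-methoxy-N,2-dimethyl-2-(triethylsilyloxy)butanamide
Conditions: (S)-2-methyl-CBS-oxazaborolidine (0.3 equiv), BH3·SMe2, toluene, −20 °C; MeOH
Reagents that add atoms: none
Why: Corey–Bakshi–Shibata reduction under reagent control, with the furyl ring as the large and the CH2 chain as the small group, should give the (6R)-alcohol, which is 1,3-syn to the C4 oxygen.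

Step 10
Reactants: 18 (6R)-alcohol
Product: 19 (2S,4R)-4-(tert-butyldimethylsilyloxy)-4-{4-[(tert-butyldimethylsilyloxy)methyl]-2-{[(2S)-2-methyloxiran-2-yl]methyl}furan-3-yl}-N-methoxy-N,2-dimethyl-2-(triethylsilyloxy)butanamide
Conditions: TBSOTf, 2,6-lutidine (excess), CH2Cl2, −78 °C
Reagents that add atoms: tert-butyldimethylsilyl trifluoromethanesulfonate CC(C)(C)[Si](C)(C)OS(=O)(=O)C(F)(F)F
Why: Silyl triflate silylation of the hindered secondary alcohol is run cold with excess base so that the 2,2-disubstituted epoxide is left alone.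

Step 11
Reactants: 19 C6 TBS ether Weinreb amide
Product: 21 (3S,5R)-5-(tert-butyldimethylsilyloxy)-5-{4-[(tert-butyldimethylsilyloxy)methyl]-2-{[(2S)-2-methyloxiran-2-yl]methyl}furan-3-yl}-3-methyl-3-(triethylsilyloxy)pentan-2-one, via lithium hemiaminal alkoxide 20 (not isolated)
Conditions: MeLi (halide-free, 3 equiv), Et2O/THF, −78 → −20 °C; aq. NH4Cl
Reagents that add atoms: methyllithium [Li]C
Why: Weinreb ketone synthesis on the remaining hindered amide adds methyl once (chelated adduct 20) and releases the C3 methyl ketone, bringing in C2, while MeLi without a Lewis acid does not open the epoxide at this temperature.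

Step 12
Reactants: 21 methyl ketone
Product: 22 (E)-N,N-dimethylhydrazone of 21 (open-chain furyl hydrazone epoxide; 4S, 6R, 10S)
Conditions: Me2NNH2 (excess), 4 Å molecular sieves, toluene, 60 °C
Reagents that add atoms: 1,1-dimethylhydrazine CN(C)N
Why: Hydrazone condensation is run aprotic and acid-free with sieves so that the hydrazine does not open the hindered epoxide, and the (E)-isomer with NMe2 turned away from quaternary C4 is expected.

Step 13
Reactants: 22 open-chain furyl hydrazone epoxide
Product: 26 bridged furan hemiketal (3S,4S,6R,10R; C4 OTES, C6 OTBS, C13 OTBS), via lithium aza-enolate 23 (not isolated), via ten-membered hydroxy hydrazone 24 (not isolated), via ten-membered hydroxy ketone 25 (not isolated)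
Conditions: LDA (1.1 equiv), THF, −78 → −20 °C; slow transfer into THF (about 2 mM), 0 → 40 °C; then CuCl2, pH 7 phosphate buffer, THF/H2O, 25 °C
Reagents that add atoms: water O
Why: Proposed new method: LDA removes a proton from the only enolizable position of the hydrazone (the C2 methyl, C4 being quaternary), and the carbon of the lithium aza-enolate attacks the unsubstituted epoxide carbon C1 in an SN2 opening that forms C1–C2 and frees the C10 alkoxide with its C–O bond intact. The closest known reactions are the intermolecular opening of terminal and 2,2-disubstituted epoxides by lithiated N,N-dimethylhydrazones and the macrocyclization of sulfone- or cyanohydrin-stabilized carbanions onto allylic halides to give ten-membered carbocycles. The carbocycle closes in the endo mode with respect to the epoxide (both epoxide carbons end in the ten-membered ring), and after copper-assisted hydrazone hydrolysis the oxolane closes by 5-exo-trig addition of the C10 hydroxyl to the C3 ketone across the ring. C10 keeps the configuration brought in with the glycidol, and the only new stereocentre, hemiketal carbon C3, is set under thermodynamic control because the one-atom oxygen bridge can span C3 and C10 only cis, which puts the C3 hydroxyl and the C10 methyl on the same face of the oxolane. The step needs intramolecular C-alkylation at the CH2 terminus to win over oligomerization, N-alkylation, attack at the quaternary epoxide carbon and base-induced isomerization of the epoxide to an allylic alkoxide through C9; the ortho placement of the two arms on the rigid furan, high dilution, the steric bias of the 2,2-disubstituted epoxide and only a slight excess of amide base are what should secure it.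

Step 14
Reactants: 26 bridged furan hemiketal
Product: 27 triol (3S,4S,6R,10R; free OH at C3, C4 and C13, C6 OTBS)
Conditions: HF·pyridine, pyridine, THF, 0 → 25 °C, followed by TLC
Reagents that add atoms: none
Why: Fluoride-mediated silyl ether cleavage is graded by sterics, so the primary C13 TBS ether and the C4 TES ether should go well before the secondary C6 TBS ether, which is wedged between the furan and the quaternary C4 region.

Step 15
Reactants: 27 triol
Product: 28 C4,C13-diacetate (3S,4S,6R,10R; free hemiketal OH, C6 OTBS)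
Conditions: Ac2O, DMAP, Et3N, CH2Cl2, 0 → 25 °C
Reagents that add atoms: acetic anhydride CC(=O)OC(C)=O
Why: DMAP-catalysed acyl transfer acetylates the primary C13 and the tertiary C4 hydroxyl, while the hemiketal hydroxyl at C3, flanked by the ring oxygen and quaternary C4, is expected to react last.

Step 16
Reactants: 28 C4,C13-diacetate
Product: 30 γ-hydroxybutenolide (C12 lactone carbonyl, C8 OH, mixture at C8), via furan endoperoxide 29 (not isolated)
Conditions: O2, visible light, tetraphenylporphyrin (cat.), i-Pr2NEt, CH2Cl2, −78 → 25 °C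
Reagents that add atoms: dioxygen O=O
Why: [4+2] cycloaddition of singlet oxygen across C8/C12 of the furan and base-mediated Kornblum–DeLaMare fragmentation of endoperoxide 29 through its only bridgehead hydrogen (C12–H) place the carbonyl at C12 and the hydroxyl at C8, whose configuration is of no consequence.

Step 17
Reactants: 30 γ-hydroxybutenolide
Product: 32 C6 TBS ether of the target (8E dienol lactone), via C8 trifluoroacetate 31 (not isolated)
Conditions: (CF3CO)2O, pyridine, CH2Cl2, −40 → 0 °C; aq. NaHCO3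
Reagents that add atoms: none
Why: Acylation of the pseudo-acid hydroxyl at C8 and E1-type loss of trifluoroacetate (proton lost from C9) dehydrate the hydroxybutenolide to the γ-ylidene butenolide, the C8=C9 geometry (C7 and C10 cis) being dictated by the bridged ring and any trifluoroacetate formed at C3–OH being hydrolysed on bicarbonate work-up.

Step 18
Reactants: 32 C6 TBS ether of the target
Product: 33 CNP0203479.1
Conditions: HF·pyridine, pyridine, THF, 0 → 25 °C
Reagents that add atoms: none
Why: Buffered, mildly acidic fluoride cleavage removes the last silyl ether while the two acetates, the hemiketal and the base-sensitive dienol lactone with its allylic acetate should survive.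

**Compound list**
1 | 3,4-dibromofuran | Brc1cocc1Br | starting material
2 | 3-bromo-4-lithiofuran | [Li]c1cocc1Br | intermediate
3 | lithium (4-bromofuran-3-yl)(dimethylamino)methanolate | [Li]OC(N(C)C)c1cocc1Br | intermediate
4 | 4-bromofuran-3-carbaldehyde | O=Cc1cocc1Br | intermediate
5 | (4-bromofuran-3-yl)methanol | OCc1cocc1Br | intermediate
6 | [(4-bromofuran-3-yl)methoxy](tert-butyl)dimethylsilane | CC(C)(C)[Si](C)(C)OCc1cocc1Br | intermediate
7 | (R)-2-methylglycidol, [(2R)-2-methyloxiran-2-yl]methanol | OC[C@]1(C)CO1 | starting material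
8 | [(2S)-2-methyloxiran-2-yl]methyl 4-methylbenzenesulfonate | Cc1ccc(cc1)S(=O)(=O)OC[C@]1(C)CO1 | intermediate
9 | 3-bromo-4-[(tert-butyldimethylsilyloxy)methyl]-2-lithiofuran | [Li]c1occ(CO[Si](C)(C)C(C)(C)C)c1Br | intermediate
10 | (2S)-3-{3-bromo-4-[(tert-butyldimethylsilyloxy)methyl]furan-2-yl}-2-hydroxy-2-methylpropyl 4-methylbenzenesulfonate | Cc1ccc(cc1)S(=O)(=O)OC[C@](O)(C)Cc1occ(CO[Si](C)(C)C(C)(C)C)c1Br | intermediate
11 | 3-bromo-4-[(tert-butyldimethylsilyloxy)methyl]-2-{[(2S)-2-methyloxiran-2-yl]methyl}furan | Brc1c(C[C@@]2(C)CO2)occ1CO[Si](C)(C)C(C)(C)C | intermediate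
12 | (S)-citramalic acid, (2S)-2-hydroxy-2-methylbutanedioic acid | C[C@](O)(CC(=O)O)C(=O)O | starting material
13 | (2S)-2-hydroxy-N1,N4-dimethoxy-N1,N4,2-trimethylbutanediamide | C[C@](O)(CC(=O)N(C)OC)C(=O)N(C)OC | intermediate
14 | (2S)-N1,N4-dimethoxy-N1,N4,2-trimethyl-2-(triethylsilyloxy)butanediamide | C[C@](O[Si](CC)(CC)CC)(CC(=O)N(C)OC)C(=O)N(C)OC | intermediate
15 | 4-[(tert-butyldimethylsilyloxy)methyl]-3-lithio-2-{[(2S)-2-methyloxiran-2-yl]methyl}furan | [Li]c1c(C[C@@]2(C)CO2)occ1CO[Si](C)(C)C(C)(C)C | intermediate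
16 | lithium hemiaminal alkoxide from addition of 15 to the CH2-bound amide of 14 | C[C@](O[Si](CC)(CC)CC)(CC(O[Li])(N(C)OC)c1c(C[C@@]2(C)CO2)occ1CO[Si](C)(C)C(C)(C)C)C(=O)N(C)OC | intermediate
17 | (2S)-4-{4-[(tert-butyldimethylsilyloxy)methyl]-2-{[(2S)-2-methyloxiran-2-yl]methyl}furan-3-yl}-N-methoxy-N,2-dimethyl-4-oxo-2-(triethylsilyloxy)butanamide | C[C@](O[Si](CC)(CC)CC)(CC(=O)c1c(C[C@@]2(C)CO2)occ1CO[Si](C)(C)C(C)(C)C)C(=O)N(C)OC | intermediate
18 | (2S,4R)-4-hydroxy analogue of 17 (C6 alcohol, 6R) | C[C@](O[Si](CC)(CC)CC)(C[C@@H](O)c1c(C[C@@]2(C)CO2)occ1CO[Si](C)(C)C(C)(C)C)C(=O)N(C)OC | intermediate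
19 | (2S,4R)-4-(tert-butyldimethylsilyloxy) analogue of 18 (C6 OTBS) | C[C@](O[Si](CC)(CC)CC)(C[C@@H](O[Si](C)(C)C(C)(C)C)c1c(C[C@@]2(C)CO2)occ1CO[Si](C)(C)C(C)(C)C)C(=O)N(C)OC | intermediate
20 | lithium hemiaminal alkoxide from addition of MeLi to the C3 amide of 19 | CC(O[Li])(N(C)OC)[C@@](C)(O[Si](CC)(CC)CC)C[C@@H](O[Si](C)(C)C(C)(C)C)c1c(C[C@@]2(C)CO2)occ1CO[Si](C)(C)C(C)(C)C | intermediate
21 | (3S,5R)-5-(tert-butyldimethylsilyloxy)-5-{4-[(tert-butyldimethylsilyloxy)methyl]-2-{[(2S)-2-methyloxiran-2-yl]methyl}furan-3-yl}-3-methyl-3-(triethylsilyloxy)pentan-2-one | CC(=O)[C@@](C)(O[Si](CC)(CC)CC)C[C@@H](O[Si](C)(C)C(C)(C)C)c1c(C[C@@]2(C)CO2)occ1CO[Si](C)(C)C(C)(C)C | intermediate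
22 | (E)-N,N-dimethylhydrazone of 21 (open-chain furyl hydrazone epoxide, key-step precursor) | CN(C)/N=C(\C)[C@@](C)(O[Si](CC)(CC)CC)C[C@@H](O[Si](C)(C)C(C)(C)C)c1c(C[C@@]2(C)CO2)occ1CO[Si](C)(C)C(C)(C)C | intermediate
23 | lithium aza-enolate of 22 (C2 deprotonated) | [Li]N(N(C)C)C(=C)[C@@](C)(O[Si](CC)(CC)CC)C[C@@H](O[Si](C)(C)C(C)(C)C)c1c(C[C@@]2(C)CO2)occ1CO[Si](C)(C)C(C)(C)C | intermediate
24 | furan-fused ten-membered C10 hydroxy C3 dimethylhydrazone (4S,6R,10R) | CC(C)(C)[Si](C)(C)OCc1coc2C[C@@](O)(C)CC/C(=N\N(C)C)[C@@](C)(O[Si](CC)(CC)CC)C[C@@H](O[Si](C)(C)C(C)(C)C)c12 | intermediate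
25 | furan-fused ten-membered C10 hydroxy C3 ketone (4S,6R,10R) | CC(C)(C)[Si](C)(C)OCc1coc2C[C@@](O)(C)CCC(=O)[C@@](C)(O[Si](CC)(CC)CC)C[C@@H](O[Si](C)(C)C(C)(C)C)c12 | intermediate
26 | bridged furan hemiketal (3S,4S,6R,10R): carbocycle C1–C10 fused to the furan at C7–C8, oxygen bridge C3–O–C10, C3 OH, C4 Me/OTES, C6 OTBS, C10 Me, C13 OTBS (key-step product) | CC(C)(C)[Si](C)(C)OCc1coc2C[C@@]3(C)CC[C@](O)(O3)[C@@](C)(O[Si](CC)(CC)CC)C[C@@H](O[Si](C)(C)C(C)(C)C)c12 | intermediate
27 | triol of 26 (3S,4S,6R,10R): free OH at C3, C4, C13; C6 OTBS | OCc1coc2C[C@@]3(C)CC[C@](O)(O3)[C@@](C)(O)C[C@@H](O[Si](C)(C)C(C)(C)C)c12 | intermediate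
28 | C4,C13-diacetate of 27 (3S,4S,6R,10R) | CC(=O)OCc1coc2C[C@@]3(C)CC[C@](O)(O3)[C@@](C)(OC(C)=O)C[C@@H](O[Si](C)(C)C(C)(C)C)c12 | intermediate
29 | furan endoperoxide of 28 (O–O bridge between C8 and C12) | CC(=O)OCC1=C2[C@H](O[Si](C)(C)C(C)(C)C)C[C@](C)(OC(C)=O)[C@]3(O)CC[C@@](C)(O3)CC24OOC1O4 | intermediate
30 | γ-hydroxybutenolide (C12 carbonyl, C8 OH; 3S,4S,6R,10R) | CC(=O)OCC1=C2[C@H](O[Si](C)(C)C(C)(C)C)C[C@](C)(OC(C)=O)[C@]3(O)CC[C@@](C)(O3)CC2(O)OC1=O | intermediate
31 | C8 trifluoroacetate of 30 | CC(=O)OCC1=C2[C@H](O[Si](C)(C)C(C)(C)C)C[C@](C)(OC(C)=O)[C@]3(O)CC[C@@](C)(O3)CC2(OC(=O)C(F)(F)F)OC1=O | intermediate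
32 | C6 tert-butyldimethylsilyl ether of the target (3S,4S,6R,10R,8E) | CC(=O)OCC1=C2[C@H](O[Si](C)(C)C(C)(C)C)C[C@](C)(OC(C)=O)[C@]3(O)CC[C@@](C)(O3)/C=C2/OC1=O | intermediate
33 | CNP0203479.1 (3S,4S,6R,10R,8E) | CC(=O)OCC1=C2/C(=C\[C@@]3(C)CC[C@](O)(O3)[C@@](C)(OC(C)=O)C[C@H]2O)OC1=O | target

**Step count and risk**
Total step count: 18. Longest linear sequence: 15 steps (from 3,4-dibromofuran: steps 1, 2, 4, 5, 8–18).

Steps most likely to fail:

1. Step 13 (proposed new method). The aza-enolate may alkylate a second molecule faster than it closes the strained ten-membered ring (oligomerization), the base may isomerize the epoxide to an allylic alkoxide by removing a C9 proton, or the ring may not close at all. The fallback uses known chemistry and forms C1=C2 by ring-closing metathesis instead of alkylation. It sets out from 19. Dimethylsulfonium methylide (Me3SI, n-BuLi, THF, −10 → 25 °C) homologates the epoxide to the tertiary allylic alcohol, vinyl carbinol amide F1. Vinylmagnesium bromide (THF, 0 °C) converts the Weinreb amide into the vinyl ketone, hydroxy dienone F2. Ring-closing metathesis (second-generation Hoveyda–Grubbs catalyst, toluene, high dilution, 80 °C) joins C1 and C2, and the resulting cis-γ-hydroxy enone should rest as the bridged dihydrofuran hemiketal F3. Diimide reduction (2-nitrobenzenesulfonohydrazide, Et3N, CH2Cl2, 25 °C) saturates C1=C2 without touching the furan, and the route is rejoined at 26.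

2. Step 15. Acyl transfer may not discriminate between the tertiary C4 hydroxyl and the hemiketal hydroxyl, or the hemiketal may open under base so that the freed C10 hydroxyl is acetylated and the oxygen bridge is lost. The fallback sets out from 27. The hemiketal is locked as its methyl ketal (PPTS, MeOH, 25 °C) to give methyl ketal diol F4. Acetylation (Ac2O, DMAP, Et3N, CH2Cl2) can then only give methyl ketal diacetate F5. Mild aqueous acid (AcOH/THF/H2O, 25 °C) hydrolyses the ketal, and the route is rejoined at 28.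

3. Step 9. Facial selectivity may be poor, because the catalyst may not distinguish well between the doubly ortho-substituted, twisted furyl group and the neopentyl-type chain. The fallback sets out from 17 and corrects the centre by SN2 inversion. A non-selective reduction (NaBH4, MeOH, −20 °C) is accepted and the C6 epimers are separated. The unwanted (6S)-alcohol F6 is inverted by a Mitsunobu reaction (4-nitrobenzoic acid, PPh3, DIAD, toluene, 0 °C) to the (6R)-4-nitrobenzoate F7. Methanolysis (K2CO3, MeOH, 0 °C) rejoins the route at 18.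

Further compounds
F1 | step 13 | (2S,4R)-4-(tert-butyldimethylsilyloxy)-4-{4-[(tert-butyldimethylsilyloxy)methyl]-2-[(2S)-2-hydroxy-2-methylbut-3-en-1-yl]furan-3-yl}-N-methoxy-N,2-dimethyl-2-(triethylsilyloxy)butanamide | C[C@](O[Si](CC)(CC)CC)(C[C@@H](O[Si](C)(C)C(C)(C)C)c1c(C[C@@](O)(C)C=C)occ1CO[Si](C)(C)C(C)(C)C)C(=O)N(C)OC
F2 | step 13 | (4S,6R)-6-(tert-butyldimethylsilyloxy)-6-{4-[(tert-butyldimethylsilyloxy)methyl]-2-[(2S)-2-hydroxy-2-methylbut-3-en-1-yl]furan-3-yl}-4-methyl-4-(triethylsilyloxy)hex-1-en-3-one | C=CC(=O)[C@@](C)(O[Si](CC)(CC)CC)C[C@@H](O[Si](C)(C)C(C)(C)C)c1c(C[C@@](O)(C)C=C)occ1CO[Si](C)(C)C(C)(C)C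
F3 | step 13 | 1,2-didehydro analogue of 26 (bridged 2,5-dihydrofuran hemiketal, C1=C2 cis, other centres as in 26) | CC(C)(C)[Si](C)(C)OCc1coc2C[C@@]3(C)C=C[C@](O)(O3)[C@@](C)(O[Si](CC)(CC)CC)C[C@@H](O[Si](C)(C)C(C)(C)C)c12
F4 | step 15 | C3 methyl ketal of 27 (C4 and C13 OH free, C6 OTBS) | OCc1coc2C[C@@]3(C)CC[C@](OC)(O3)[C@@](C)(O)C[C@@H](O[Si](C)(C)C(C)(C)C)c12
F5 | step 15 | C3 methyl ketal of 28 (C4 and C13 acetates, C6 OTBS) | CC(=O)OCc1coc2C[C@@]3(C)CC[C@](OC)(O3)[C@@](C)(OC(C)=O)C[C@@H](O[Si](C)(C)C(C)(C)C)c12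
F6 | step 9 | (2S,4S)-4-hydroxy epimer of 18 (C6 alcohol, 6S) | C[C@](O[Si](CC)(CC)CC)(C[C@H](O)c1c(C[C@@]2(C)CO2)occ1CO[Si](C)(C)C(C)(C)C)C(=O)N(C)OC
F7 | step 9 | (6R)-4-nitrobenzoate of 18 | C[C@](O[Si](CC)(CC)CC)(C[C@@H](OC(=O)c1ccc(cc1)[N+](=O)[O-])c1c(C[C@@]2(C)CO2)occ1CO[Si](C)(C)C(C)(C)C)C(=O)N(C)OC
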